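**Retrosynthetic overview**

1. Fertidin 23 comes from jaeschkeanadiol 21 by selective acylation of the secondary C4 hydroxyl with 4-methoxybenzoyl chloride 22.
2. The seven-membered ring is formed last, by ring-closing metathesis (C6=C7) of the allyl/methallyl diene diol 20.
3. The C4–C5 bond and the C4 carbinol come from chelation-controlled methallylation of β-hydroxy aldehyde 18 with stannane 19.
4. C3 comes from isopropyl addition to cyclopentanone 14; C3a and C8a come from Michael addition of lithiated 1,3-dithiane to enone 4 (anti to the silyloxy group), then enolate allylation (anti to the dithiane), after which the enone carbonyl is deoxygenated.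
5. The five-membered ring is present from the start in silyloxy enone 1, whose single stereocentre relays to C3a, C8a, C3 and C4 before it is erased.

Assumption: (4R)-4-[(tert-butyldimethylsilyl)oxy]cyclopent-2-en-1-one is bought enantiopure; atom numbers in the text are those of the octahydroazulene skeleton of the target (C3 carbinol with isopropyl, C3a ring-fusion CH, C4 ester carbon, C8a quaternary carbon).

**Route**

Step 1
Reactants: 1 (4R)-4-[(tert-butyldimethylsilyl)oxy]cyclopent-2-en-1-one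
Product: 2 (4R)-4-[(tert-butyldimethylsilyl)oxy]-2-iodocyclopent-2-en-1-one
Conditions: I2, pyridine, CH2Cl2, 0 °C → rt
Reagents that add atoms: iodine, II
Why: Baylis–Hillman-type α-iodination (conjugate addition of pyridine, iodination of the enolate, loss of pyridine) functionalises only the α-carbon and leaves the silyl ether and its stereocentre untouched.

Step 2
Reactants: 2 (4R)-4-[(tert-butyldimethylsilyl)oxy]-2-iodocyclopent-2-en-1-one; 3 tetramethylstannane
Product: 4 (4R)-4-[(tert-butyldimethylsilyl)oxy]-2-methylcyclopent-2-en-1-one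
Conditions: Me4Sn, PdCl2(PhCN)2 (5 mol %), AsPh3 (10 mol %), CuI (10 mol %), NMP, 80 °C
Reagents that add atoms: tetramethylstannane (3), C[Sn](C)(C)C
Why: Stille cross-coupling of the α-iodoenone, accelerated by CuI and the weakly bound AsPh3 ligand, installs the future angular methyl under neutral conditions that do not eliminate the β-silyloxy group.

Step 3
Reactants: 4 (4R)-4-[(tert-butyldimethylsilyl)oxy]-2-methylcyclopent-2-en-1-one; 5 1,3-dithiane; 6 allyl bromide
Product: 9 (2R,3R,4R)-4-[(tert-butyldimethylsilyl)oxy]-3-(1,3-dithian-2-yl)-2-methyl-2-(prop-2-en-1-yl)cyclopentan-1-one, via 2-lithio-1,3-dithiane 7 (not isolated), via lithium enolate 8 (not isolated)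
Conditions: 5, n-BuLi, THF, −30 °C; HMPA (2.5 equiv), −78 °C; 4, −78 °C; then 6 (3 equiv), −78 → −30 °C
Reagents that add atoms: 1,3-dithiane (5), C1CSCSC1; allyl bromide (6), C=CCBr
Why: Intermolecular Michael addition of the sulfur-stabilised carbanion 7 (HMPA favours 1,4-attack) occurs anti to the silyloxy group, and the regiodefined enolate 8 is then C-allylated anti to the new dithianyl group, so the quaternary carbon carries allyl trans and methyl cis to the dithiane.

Step 4
Reactants: 9 (2R,3R,4R)-4-[(tert-butyldimethylsilyl)oxy]-3-(1,3-dithian-2-yl)-2-methyl-2-(prop-2-en-1-yl)cyclopentan-1-one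
Product: 10 (2R,3R,4R)-4-[(tert-butyldimethylsilyl)oxy]-3-(1,3-dithian-2-yl)-2-methyl-2-(prop-2-en-1-yl)cyclopentan-1-ol (both C1 epimers; this centre is removed in step 6)
Conditions: NaBH4, MeOH, 0 °C → rt
Reagents that add atoms: none
Why: Hydride reduction of the only carbonyl group proceeds chemoselectively, and the configuration of the new carbinol is irrelevant because it is deleted two steps later.

Step 5
Reactants: 10 (2R,3R,4R)-4-[(tert-butyldimethylsilyl)oxy]-3-(1,3-dithian-2-yl)-2-methyl-2-(prop-2-en-1-yl)cyclopentan-1-ol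
Product: 11 O-[(2R,3R,4R)-4-[(tert-butyldimethylsilyl)oxy]-3-(1,3-dithian-2-yl)-2-methyl-2-(prop-2-en-1-yl)cyclopentyl] O-phenyl carbonothioate (both C1 epimers)
Conditions: PhOC(S)Cl, pyridine, DMAP, CH2Cl2, rt
Reagents that add atoms: O-phenyl chlorothionoformate, S=C(Cl)Oc1ccccc1
Why: DMAP-catalysed O-thioacylation gives the Barton–McCombie precursor without generating an alkoxide, which rules out 1,3-silyl migration to the new hydroxyl.

Step 6
Reactants: 11 O-[(2R,3R,4R)-4-[(tert-butyldimethylsilyl)oxy]-3-(1,3-dithian-2-yl)-2-methyl-2-(prop-2-en-1-yl)cyclopentyl] O-phenyl carbonothioate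
Product: 12 tert-butyl{[(1R,2R,3R)-2-(1,3-dithian-2-yl)-3-methyl-3-(prop-2-en-1-yl)cyclopentyl]oxy}dimethylsilane
Conditions: Bu3SnH (1.5 equiv), AIBN (cat.), toluene, 100 °C
Reagents that add atoms: none
Why: In this Barton–McCombie radical deoxygenation the stannyl radical adds to the thiocarbonyl much faster than it attacks thioacetal sulfur, and the resulting secondary radical has no favourable cyclisation onto the allyl group before it is reduced by Bu3SnH.

Step 7
Reactants: 12 tert-butyl{[(1R,2R,3R)-2-(1,3-dithian-2-yl)-3-methyl-3-(prop-2-en-1-yl)cyclopentyl]oxy}dimethylsilane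
Product: 13 (1R,2R,3R)-2-(1,3-dithian-2-yl)-3-methyl-3-(prop-2-en-1-yl)cyclopentan-1-ol
Conditions: TBAF, THF, rt
Reagents that add atoms: none
Why: Fluoride-induced desilylation cleaves the only fluoride-labile group in the molecule.

Step 8
Reactants: 13 (1R,2R,3R)-2-(1,3-dithian-2-yl)-3-methyl-3-(prop-2-en-1-yl)cyclopentan-1-ol
Product: 14 (2R,3R)-2-(1,3-dithian-2-yl)-3-methyl-3-(prop-2-en-1-yl)cyclopentan-1-one
Conditions: SO3·pyridine, DMSO, iPr2NEt, CH2Cl2, 0 °C
Reagents that add atoms: none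
Why: Parikh–Doering oxidation (activated DMSO) gives the ketone without oxidising the thioacetal sulfurs and is mild enough not to epimerise the α-carbon that carries the dithiane.

Step 9
Reactants: 14 (2R,3R)-2-(1,3-dithian-2-yl)-3-methyl-3-(prop-2-en-1-yl)cyclopentan-1-one; 15 isopropylmagnesium chloride
Product: 17 (1R,2R,3R)-2-(1,3-dithian-2-yl)-3-methyl-1-(propan-2-yl)-3-(prop-2-en-1-yl)cyclopentan-1-ol, via isopropylcerium dichloride 16 (not isolated)
Conditions: CeCl3 (anhydrous), 15, THF, −78 °C, 1 h; then 14, −78 → 0 °C; aq NH4Cl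
Reagents that add atoms: isopropylmagnesium chloride (15), CC(C)[Mg]Cl
Why: 1,2-Addition of the weakly basic organocerium reagent (Imamoto conditions) suppresses enolisation and β-hydride reduction, and attack anti to the adjacent dithianyl group (the face also free of the cis methyl) places isopropyl trans and the new tertiary hydroxyl cis to the dithiane.

Step 10
Reactants: 17 (1R,2R,3R)-2-(1,3-dithian-2-yl)-3-methyl-1-(propan-2-yl)-3-(prop-2-en-1-yl)cyclopentan-1-ol
Product: 18 (1R,2R,5R)-2-hydroxy-5-methyl-2-(propan-2-yl)-5-(prop-2-en-1-yl)cyclopentane-1-carbaldehyde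
Conditions: MeI, CaCO3, MeCN/H2O 4:1, 45 °C; used crude
Reagents that add atoms: water, O
Why: Alkylative hydrolysis of the dithioacetal (S-methylation, then attack of water) unmasks the aldehyde under buffered near-neutral conditions that avoid retro-aldol cleavage, dehydration or epimerisation of the β-hydroxy aldehyde.

Step 11
Reactants: 18 (1R,2R,5R)-2-hydroxy-5-methyl-2-(propan-2-yl)-5-(prop-2-en-1-yl)cyclopentane-1-carbaldehyde; 19 tributyl(2-methylprop-2-en-1-yl)stannane
Product: 20 (1R,2S,3R)-2-[(1S)-1-hydroxy-3-methylbut-3-en-1-yl]-3-methyl-1-(propan-2-yl)-3-(prop-2-en-1-yl)cyclopentan-1-ol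
Conditions: MgBr2·OEt2 (3 equiv), CH2Cl2, −78 °C; then 19 (2.5 equiv), −78 → −20 °C
Reagents that add atoms: tributyl(2-methylprop-2-en-1-yl)stannane (19), CC(=C)C[Sn](CCCC)(CCCC)CCCC
Why: In this chelation-controlled carbonyl allylation MgBr2 ties the tertiary hydroxyl and the aldehyde oxygen into a six-membered chelate, and the methallylstannane attacks the aldehyde face on the side of the ring hydrogen, away from the quaternary carbon and its cis methyl, which gives the (S)-carbinol.

Step 12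
Reactants: 20 (1R,2S,3R)-2-[(1S)-1-hydroxy-3-methylbut-3-en-1-yl]-3-methyl-1-(propan-2-yl)-3-(prop-2-en-1-yl)cyclopentan-1-ol
Product: 21 jaeschkeanadiol, (3R,3aS,4S,8aR)-6,8a-dimethyl-3-(propan-2-yl)-1,2,3,3a,4,5,8,8a-octahydroazulene-3,4-diol
Conditions: second-generation Grubbs catalyst RuCl2(=CHPh)(PCy3)(H2IMes) (5 mol %), CH2Cl2 (5 mM), 40 °C
Reagents that add atoms: none
Why: Ring-closing olefin metathesis between the allyl and methallyl groups closes the trans-fused seven-membered ring with the trisubstituted alkene in the required position, tolerates the free diol and is driven by loss of ethene.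

Step 13
Reactants: 21 jaeschkeanadiol; 22 4-methoxybenzoyl chloride
Product: 23 Fertidin, (3R,3aS,4S,8aR)-3-hydroxy-6,8a-dimethyl-3-(propan-2-yl)-1,2,3,3a,4,5,8,8a-octahydroazulen-4-yl 4-methoxybenzoate
Conditions: 22 (1.5 equiv), Et3N, DMAP (cat.), CH2Cl2, 0 °C → rt
Reagents that add atoms: 4-methoxybenzoyl chloride (22), COc1ccc(cc1)C(Cl)=O
Why: DMAP-catalysed acylation is selective for the secondary hydroxyl because the tertiary hydroxyl flanked by the isopropyl group and the ring fusion is far less reactive.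

**Compound list**

1 | (4R)-4-[(tert-butyldimethylsilyl)oxy]cyclopent-2-en-1-one | O=C1C=C[C@H](O[Si](C)(C)C(C)(C)C)C1 | starting material
2 | (4R)-4-[(tert-butyldimethylsilyl)oxy]-2-iodocyclopent-2-en-1-one | O=C1C(I)=C[C@H](O[Si](C)(C)C(C)(C)C)C1 | intermediate
3 | tetramethylstannane | C[Sn](C)(C)C | starting material
4 | (4R)-4-[(tert-butyldimethylsilyl)oxy]-2-methylcyclopent-2-en-1-one | O=C1C(C)=C[C@H](O[Si](C)(C)C(C)(C)C)C1 | intermediate
5 | 1,3-dithiane | C1CSCSC1 | starting material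
6 | allyl bromide (3-bromoprop-1-ene) | C=CCBr | starting material
7 | 2-lithio-1,3-dithiane | [Li]C1SCCCS1 | intermediate
8 | lithium (3R,4R)-4-[(tert-butyldimethylsilyl)oxy]-3-(1,3-dithian-2-yl)-2-methylcyclopent-1-en-1-olate | [Li]OC1=C(C)[C@@H](C2SCCCS2)[C@H](O[Si](C)(C)C(C)(C)C)C1 | intermediate
9 | (2R,3R,4R)-4-[(tert-butyldimethylsilyl)oxy]-3-(1,3-dithian-2-yl)-2-methyl-2-(prop-2-en-1-yl)cyclopentan-1-one | O=C1C[C@@H](O[Si](C)(C)C(C)(C)C)[C@H](C2SCCCS2)[C@@]1(C)CC=C | intermediate
10 | (2R,3R,4R)-4-[(tert-butyldimethylsilyl)oxy]-3-(1,3-dithian-2-yl)-2-methyl-2-(prop-2-en-1-yl)cyclopentan-1-ol, both C1 epimers | OC1C[C@@H](O[Si](C)(C)C(C)(C)C)[C@H](C2SCCCS2)[C@@]1(C)CC=C | intermediate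
11 | O-[(2R,3R,4R)-4-[(tert-butyldimethylsilyl)oxy]-3-(1,3-dithian-2-yl)-2-methyl-2-(prop-2-en-1-yl)cyclopentyl] O-phenyl carbonothioate, both C1 epimers | S=C(Oc1ccccc1)OC2C[C@@H](O[Si](C)(C)C(C)(C)C)[C@H](C3SCCCS3)[C@@]2(C)CC=C | intermediate
12 | tert-butyl{[(1R,2R,3R)-2-(1,3-dithian-2-yl)-3-methyl-3-(prop-2-en-1-yl)cyclopentyl]oxy}dimethylsilane | C1C[C@@H](O[Si](C)(C)C(C)(C)C)[C@H](C2SCCCS2)[C@@]1(C)CC=C | intermediate
13 | (1R,2R,3R)-2-(1,3-dithian-2-yl)-3-methyl-3-(prop-2-en-1-yl)cyclopentan-1-ol | C1C[C@@H](O)[C@H](C2SCCCS2)[C@@]1(C)CC=C | intermediate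
14 | (2R,3R)-2-(1,3-dithian-2-yl)-3-methyl-3-(prop-2-en-1-yl)cyclopentan-1-one | C1CC(=O)[C@H](C2SCCCS2)[C@@]1(C)CC=C | intermediate
15 | isopropylmagnesium chloride | CC(C)[Mg]Cl | starting material
16 | isopropylcerium dichloride | CC(C)[Ce](Cl)Cl | intermediate
17 | (1R,2R,3R)-2-(1,3-dithian-2-yl)-3-methyl-1-(propan-2-yl)-3-(prop-2-en-1-yl)cyclopentan-1-ol | C1C[C@@](O)(C(C)C)[C@H](C2SCCCS2)[C@@]1(C)CC=C | intermediate
18 | (1R,2R,5R)-2-hydroxy-5-methyl-2-(propan-2-yl)-5-(prop-2-en-1-yl)cyclopentane-1-carbaldehyde | C1C[C@@](O)(C(C)C)[C@H](C=O)[C@@]1(C)CC=C | intermediate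
19 | tributyl(2-methylprop-2-en-1-yl)stannane | CC(=C)C[Sn](CCCC)(CCCC)CCCC | starting material
20 | (1R,2S,3R)-2-[(1S)-1-hydroxy-3-methylbut-3-en-1-yl]-3-methyl-1-(propan-2-yl)-3-(prop-2-en-1-yl)cyclopentan-1-ol | C=C(C)C[C@H](O)[C@@H]1[C@@](C)(CC=C)CC[C@@]1(O)C(C)C | intermediate
21 | jaeschkeanadiol, (3R,3aS,4S,8aR)-6,8a-dimethyl-3-(propan-2-yl)-1,2,3,3a,4,5,8,8a-octahydroazulene-3,4-diol | O[C@H]1CC(C)=CC[C@@]2(C)CC[C@@](O)(C(C)C)[C@H]12 | intermediate
22 | 4-methoxybenzoyl chloride | COc1ccc(cc1)C(Cl)=O | starting material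
23 | Fertidin, (3R,3aS,4S,8aR)-3-hydroxy-6,8a-dimethyl-3-(propan-2-yl)-1,2,3,3a,4,5,8,8a-octahydroazulen-4-yl 4-methoxybenzoate | COc1ccc(C(=O)O[C@H]2CC(C)=CC[C@@]3(C)CC[C@@](O)(C(C)C)[C@H]23)cc1 | target

**Totals**

Total step count: 13. Longest linear sequence: 13 steps (1 → 23).

**Three steps most likely to fail, with fallbacks**

Step 3. The direct C-allylation of the hindered, tetrasubstituted enolate 8 may be slow, and proton transfer would then erode regiochemistry or eliminate the silyloxy group. The fallback sets out from 4 and returns at 9. The Michael addition of 7 to 4 is run as before, but enolate 8 is quenched on oxygen with allyl chloroformate at −78 °C to give prop-2-en-1-yl (3R,4R)-4-[(tert-butyldimethylsilyl)oxy]-3-(1,3-dithian-2-yl)-2-methylcyclopent-1-en-1-yl carbonate F1. Treating this with Pd(PPh3)4 (zerovalent palladium, 5 mol %) in THF at rt triggers decarboxylative Tsuji allylation: the enolate is regenerated regiospecifically next to the π-allylpalladium cation and is allylated anti to the dithiane, giving 9.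

Step 9. Isopropyl transfer to the hindered, enolisable ketone 14 may give reduction or enolisation (with epimerisation at C3a) instead of addition. The fallback sets out from 14 and returns at 21.
- The smaller sp2 nucleophile isopropenylmagnesium bromide, which has no transferable β-hydride, is added with CeCl3 (THF, −78 °C) from the same face to give (1S,2R,3R)-2-(1,3-dithian-2-yl)-3-methyl-1-(prop-1-en-2-yl)-3-(prop-2-en-1-yl)cyclopentan-1-ol F2.
- MeI/CaCO3 in aqueous MeCN then gives (1R,2S,5R)-2-hydroxy-5-methyl-2-(prop-1-en-2-yl)-5-(prop-2-en-1-yl)cyclopentane-1-carbaldehyde F3.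
- MgBr2·OEt2 and 19 give (1S,2S,3R)-2-[(1S)-1-hydroxy-3-methylbut-3-en-1-yl]-3-methyl-1-(prop-1-en-2-yl)-3-(prop-2-en-1-yl)cyclopentan-1-ol F4.
- Ring-closing metathesis with the second-generation Grubbs catalyst, in which the isopropenyl group on the fully substituted carbinol carbon is too hindered to compete, gives (3S,3aS,4S,8aR)-6,8a-dimethyl-3-(prop-1-en-2-yl)-1,2,3,3a,4,5,8,8a-octahydroazulene-3,4-diol F5.
- H2 (1 atm) with RhCl(PPh3)3 in benzene at rt saturates only the 1,1-disubstituted isopropenyl alkene and leaves the trisubstituted ring alkene, giving 21.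

Step 11. If the magnesium chelate does not form cleanly on the hindered tertiary hydroxyl, the aldehyde face selectivity may drop or reverse. The fallback sets out from 18 and returns at 23, replacing substrate control by stereoinversion. The epimeric adduct of 18 and 19, (1R,2S,3R)-2-[(1R)-1-hydroxy-3-methylbut-3-en-1-yl]-3-methyl-1-(propan-2-yl)-3-(prop-2-en-1-yl)cyclopentan-1-ol F6, is separated and cyclised under the step 12 conditions to (3R,3aS,4R,8aR)-6,8a-dimethyl-3-(propan-2-yl)-1,2,3,3a,4,5,8,8a-octahydroazulene-3,4-diol F7. Its secondary hydroxyl is then esterified with inversion in a Mitsunobu reaction (4-methoxybenzoic acid, PPh3, DIAD, toluene, 0 °C → rt; the tertiary hydroxyl does not react), giving 23 directly.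

**Further compounds**

F1 | step 3 | prop-2-en-1-yl (3R,4R)-4-[(tert-butyldimethylsilyl)oxy]-3-(1,3-dithian-2-yl)-2-methylcyclopent-1-en-1-yl carbonate | C=CCOC(=O)OC1=C(C)[C@@H](C2SCCCS2)[C@H](O[Si](C)(C)C(C)(C)C)C1
F2 | step 9 | (1S,2R,3R)-2-(1,3-dithian-2-yl)-3-methyl-1-(prop-1-en-2-yl)-3-(prop-2-en-1-yl)cyclopentan-1-ol | C1C[C@@](O)(C(C)=C)[C@H](C2SCCCS2)[C@@]1(C)CC=C
F3 | step 9 | (1R,2S,5R)-2-hydroxy-5-methyl-2-(prop-1-en-2-yl)-5-(prop-2-en-1-yl)cyclopentane-1-carbaldehyde | C1C[C@@](O)(C(C)=C)[C@H](C=O)[C@@]1(C)CC=C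
F4 | step 9 | (1S,2S,3R)-2-[(1S)-1-hydroxy-3-methylbut-3-en-1-yl]-3-methyl-1-(prop-1-en-2-yl)-3-(prop-2-en-1-yl)cyclopentan-1-ol | C=C(C)C[C@H](O)[C@@H]1[C@@](C)(CC=C)CC[C@@]1(O)C(C)=C
F5 | step 9 | (3S,3aS,4S,8aR)-6,8a-dimethyl-3-(prop-1-en-2-yl)-1,2,3,3a,4,5,8,8a-octahydroazulene-3,4-diol | O[C@H]1CC(C)=CC[C@@]2(C)CC[C@@](O)(C(C)=C)[C@H]12
F6 | step 11 | (1R,2S,3R)-2-[(1R)-1-hydroxy-3-methylbut-3-en-1-yl]-3-methyl-1-(propan-2-yl)-3-(prop-2-en-1-yl)cyclopentan-1-ol | C=C(C)C[C@@H](O)[C@@H]1[C@@](C)(CC=C)CC[C@@]1(O)C(C)C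
F7 | step 11 | (3R,3aS,4R,8aR)-6,8a-dimethyl-3-(propan-2-yl)-1,2,3,3a,4,5,8,8a-octahydroazulene-3,4-diol | O[C@@H]1CC(C)=CC[C@@]2(C)CC[C@@](O)(C(C)C)[C@H]12
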